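## Retrosynthetic overview

1. Target ⇒ (desilylation) its tris-TBS ether ⇒ furan ring C opened oxidatively to a 2-hydroxystilbene, the stilbenoid precursor of arylbenzofurans; the stilbene is cut at the aryl–vinyl bond (Heck) into a chiral 2-vinylphloroglucinol piece (ring A) and a 5-bromochroman piece (rings B and D).
2. Ring A piece ⇒ a salicylaldehyde whose (R)-3-methylbut-3-en-2-yl group comes from a chelation-controlled enantioselective aromatic Claisen rearrangement of the (E)-tiglyl ether of bis-silylated 2,4,6-trihydroxybenzaldehyde.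
3. Ring B/D piece ⇒ acid-catalysed prenyl–phenol cyclisation (pyran ring D) of a monosilylated 5-bromo-4,6-diprenylresorcinol, made by double aromatic Claisen rearrangement of the bis(1,1-dimethylallyl) ether of 5-bromoresorcinol.
4. Ring order: aromatic rings A and B are bought; pyran ring D is closed first (fragment stage); furan ring C is closed last, in the same flask as the fragment union.

Abbreviations: TBS = tert-butyldimethylsilyl, TBSO = tert-butyldimethylsilyloxy; ring A = benzo ring of the benzofuran, ring C = furan, ring B = aryl ring of the chroman, ring D = pyran.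

Assumption 1: tert-butyl 2-methylbut-3-en-2-yl carbonate is bought as a catalogue reverse-prenylation reagent (otherwise one operation from 2-methylbut-3-en-2-ol and Boc2O).

Assumption 2: in the Claisen step the ligand enantiomer is taken to be the one that gives the R product; both enantiomers are commercial, and the first run shows the sense of induction.

## Route

Step 1
Reactants: 1 2,4,6-trihydroxybenzaldehyde
Product: 2 2-hydroxy-4,6-bis(TBSO)benzaldehyde
Conditions: TBSCl (2.1 equiv), imidazole (2.5 equiv), DMF, 0 °C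
Reagents that add atoms: tert-butyldimethylsilyl chloride, CC(C)(C)[Si](C)(C)Cl
Why: Phenol silylation at the two more reactive hydroxyls, while the third, locked in a hydrogen bond to the formyl oxygen, stays free (the same selectivity as the standard bis-MOM protection of this aldehyde) and is reserved for the allyl ether.

Step 2
Reactants: 2 2-hydroxy-4,6-bis(TBSO)benzaldehyde
Product: 3 2-{[(2E)-2-methylbut-2-en-1-yl]oxy}-4,6-bis(TBSO)benzaldehyde
Conditions: (E)-2-methylbut-2-en-1-ol (1.3 equiv), PPh3, DIAD, THF, 0 °C → rt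
Reagents that add atoms: (E)-2-methylbut-2-en-1-ol (tiglyl alcohol), C/C=C(\C)CO
Why: Mitsunobu etherification of the acidic, hydrogen-bonded phenol with the primary allylic alcohol proceeds by SN2 attack without allylic transposition and keeps the E alkene geometry that the next step needs.

Step 3
Reactants: 3 2-{[(2E)-2-methylbut-2-en-1-yl]oxy}-4,6-bis(TBSO)benzaldehyde
Product: 4 2-hydroxy-3-[(2R)-3-methylbut-3-en-2-yl]-4,6-bis(TBSO)benzaldehyde
Conditions: Cu(OTf)2 (15 mol%), t-Bu-box (17 mol%) of the enantiomeric series that gives 4, 4 Å MS, CH2Cl2, −20 °C → rt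
Reagents that add atoms: none
Why: Proposed new method: two-point binding of the formyl oxygen and the allyl ether oxygen to [Cu(t-Bu-box)](OTf)2 (divalent copper) polarises the C–O bond and accelerates a [3,3]-sigmatropic aromatic Claisen rearrangement through a chair transition state on one face of C3, so that the E alkene geometry and the C2-symmetric ligand together set the new benzylic stereocentre as R while rearomatisation frees the 2-hydroxyl; the closest known reaction types are the Cu(OTf)2/chiral-ligand-catalysed enantioselective aromatic Claisen rearrangement of allyl 2-naphthyl ethers that carry a chelating ester and the [Cu(t-Bu-box)](SbF6)2-catalysed Claisen rearrangement of 2-alkoxycarbonyl allyl vinyl ethers.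

Step 4
Reactants: 4 2-hydroxy-3-[(2R)-3-methylbut-3-en-2-yl]-4,6-bis(TBSO)benzaldehyde
Product: 5 3,5-bis(TBSO)-2-ethenyl-6-[(2R)-3-methylbut-3-en-2-yl]phenol
Conditions: Ph3PCH3Br (3.0 equiv), NaN(SiMe3)2 (2.9 equiv), THF, 0 °C → rt
Reagents that add atoms: methyltriphenylphosphonium bromide (used as its ylide), C[P+](c1ccccc1)(c1ccccc1)c1ccccc1.[Br-]
Why: Wittig methylenation with the non-stabilised ylide converts the formyl group (present as the sodium phenoxide, hence the excess ylide) into the vinyl group without touching the remote, non-enolisable benzylic stereocentre.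

Step 5
Reactants: 6 5-bromobenzene-1,3-diol
Product: 7 1-bromo-3,5-bis[(2-methylbut-3-en-2-yl)oxy]benzene
Conditions: tert-butyl 2-methylbut-3-en-2-yl carbonate (2.4 equiv), Pd(PPh3)4 (5 mol%), THF, 0 °C
Reagents that add atoms: tert-butyl 2-methylbut-3-en-2-yl carbonate, C=CC(C)(C)OC(=O)OC(C)(C)C
Why: Tsuji–Trost O-allylation in which Pd(PPh3)4 (zerovalent palladium) ionises the tertiary carbonate with loss of CO2 and each phenoxide attacks the more substituted terminus of the 1,1-dimethyl-π-allyl complex under kinetic control at 0 °C, giving the tertiary (reverse-prenyl) aryl ethers while the aryl bromide is inert at this temperature.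

Step 6
Reactants: 7 1-bromo-3,5-bis[(2-methylbut-3-en-2-yl)oxy]benzene
Product: 9 5-bromo-4,6-bis(3-methylbut-2-en-1-yl)benzene-1,3-diol, via mono-rearranged phenol 8 (not isolated)
Conditions: xylenes, PhNEt2 (0.5 equiv), 130 °C
Reagents that add atoms: none
Why: Two consecutive thermal [3,3]-sigmatropic aromatic Claisen rearrangements turn each 1,1-dimethylallyl ether into a linear prenyl group on the ortho carbon next to bromine, because a meta halogen directs the shift to its own ortho position and a meta oxygen directs it para to itself (as in the 4,6-diallylation of resorcinol diallyl ether); no stereocentre is formed.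

Step 7
Reactants: 9 5-bromo-4,6-bis(3-methylbut-2-en-1-yl)benzene-1,3-diol
Product: 10 3-bromo-5-(TBSO)-2,4-bis(3-methylbut-2-en-1-yl)phenol
Conditions: TBSCl (1.0 equiv), imidazole (1.2 equiv), CH2Cl2, 0 °C
Reagents that add atoms: tert-butyldimethylsilyl chloride, CC(C)(C)[Si](C)(C)Cl
Why: Monosilylation of the C2-symmetric resorcinol (a statistical desymmetrisation, with unreacted diol recovered and recycled) blocks one phenol so that only one of the two prenyl groups can cyclise in the next step.

Step 8
Reactants: 10 3-bromo-5-(TBSO)-2,4-bis(3-methylbut-2-en-1-yl)phenol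
Product: 11 5-bromo-7-(TBSO)-2,2-dimethyl-6-(3-methylbut-2-en-1-yl)chromane
Conditions: p-TsOH·H2O (10 mol%), PhMe, 50 °C
Reagents that add atoms: none
Why: Biomimetic chroman closure by acid-catalysed intramolecular hydroalkoxylation, in which Markovnikov protonation of the prenyl alkene is followed by six-membered capture of the tertiary cation by the adjacent free phenol, while the prenyl group next to the silyl ether has no nucleophile and stays open.

Step 9
Reactants: 5 3,5-bis(TBSO)-2-ethenyl-6-[(2R)-3-methylbut-3-en-2-yl]phenol (1.2 equiv); 11 5-bromo-7-(TBSO)-2,2-dimethyl-6-(3-methylbut-2-en-1-yl)chromane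
Product: 13 4,6-bis(TBSO)-2-[7-(TBSO)-2,2-dimethyl-6-(3-methylbut-2-en-1-yl)chroman-5-yl]-7-[(2R)-3-methylbut-3-en-2-yl]-1-benzofuran, via hydroxystilbene 12 (not isolated)
Conditions: Pd(OAc)2 (5 mol%), P(t-Bu)3·HBF4 (10 mol%), Cy2NMe (2.5 equiv), dioxane, 60 °C; then AcOH (3 equiv), MeCN, PhI(OAc)2 (1.3 equiv), 0 °C → rt
Reagents that add atoms: none
Why: Proposed new method: a Mizoroki–Heck coupling of the hindered aryl bromide with the terminal carbon of the vinylphenol gives (E)-2-hydroxystilbene 12, and without isolation two-electron oxidation of its only free phenol by PhI(OAc)2 (trivalent iodine) generates a cation delocalised onto the stilbene carbon next to ring B, which the phenol oxygen captures in a five-membered closure before proton loss to the benzofuran, the oxidative stilbene-to-arylbenzofuran cyclisation assumed in biosynthesis; the closest known reaction types are the Heck reaction under Pd/P(t-Bu)3/Cy2NMe conditions and the PhI(OAc)2-mediated cyclisation of 2-hydroxystilbenes to 2-arylbenzofurans, here merged in one flask, and no stereocentre is formed or touched.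

Step 10
Reactants: 13 4,6-bis(TBSO)-2-[7-(TBSO)-2,2-dimethyl-6-(3-methylbut-2-en-1-yl)chroman-5-yl]-7-[(2R)-3-methylbut-3-en-2-yl]-1-benzofuran
Product: 14 2-[7-hydroxy-2,2-dimethyl-6-(3-methylbut-2-en-1-yl)-3,4-dihydro-2H-chromen-5-yl]-7-[(2R)-3-methylbut-3-en-2-yl]-1-benzofuran-4,6-diol
Conditions: TBAF (3.5 equiv), AcOH (3.5 equiv), THF, 0 °C, argon
Reagents that add atoms: none
Why: Fluoride-mediated cleavage of the three aryl silyl ethers under acetic acid buffering leaves the acid-sensitive prenyl and isopropenyl groups and the benzylic R stereocentre untouched and gives the target.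

## Compound list

1 | 2,4,6-trihydroxybenzaldehyde | O=Cc1c(O)cc(O)cc1O | starting material
2 | 2-hydroxy-4,6-bis(TBSO)benzaldehyde | O=Cc1c(O)cc(O[Si](C)(C)C(C)(C)C)cc1O[Si](C)(C)C(C)(C)C | intermediate
3 | 2-{[(2E)-2-methylbut-2-en-1-yl]oxy}-4,6-bis(TBSO)benzaldehyde | C/C=C(\C)COc1cc(O[Si](C)(C)C(C)(C)C)cc(O[Si](C)(C)C(C)(C)C)c1C=O | intermediate
4 | 2-hydroxy-3-[(2R)-3-methylbut-3-en-2-yl]-4,6-bis(TBSO)benzaldehyde | C=C(C)[C@@H](C)c1c(O)c(C=O)c(O[Si](C)(C)C(C)(C)C)cc1O[Si](C)(C)C(C)(C)C | intermediate
5 | 3,5-bis(TBSO)-2-ethenyl-6-[(2R)-3-methylbut-3-en-2-yl]phenol | C=C(C)[C@@H](C)c1c(O)c(C=C)c(O[Si](C)(C)C(C)(C)C)cc1O[Si](C)(C)C(C)(C)C | intermediate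
6 | 5-bromobenzene-1,3-diol (5-bromoresorcinol) | Oc1cc(O)cc(Br)c1 | starting material
7 | 1-bromo-3,5-bis[(2-methylbut-3-en-2-yl)oxy]benzene | C=CC(C)(C)Oc1cc(Br)cc(OC(C)(C)C=C)c1 | intermediate
8 | 3-bromo-2-(3-methylbut-2-en-1-yl)-5-[(2-methylbut-3-en-2-yl)oxy]phenol | CC(C)=CCc1c(O)cc(OC(C)(C)C=C)cc1Br | intermediate (not isolated)
9 | 5-bromo-4,6-bis(3-methylbut-2-en-1-yl)benzene-1,3-diol | CC(C)=CCc1c(O)cc(O)c(CC=C(C)C)c1Br | intermediate
10 | 3-bromo-5-(TBSO)-2,4-bis(3-methylbut-2-en-1-yl)phenol | CC(C)=CCc1c(O)cc(O[Si](C)(C)C(C)(C)C)c(CC=C(C)C)c1Br | intermediate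
11 | 5-bromo-7-(TBSO)-2,2-dimethyl-6-(3-methylbut-2-en-1-yl)chromane | CC(C)=CCc1c(O[Si](C)(C)C(C)(C)C)cc2OC(C)(C)CCc2c1Br | intermediate
12 | 2-[(E)-2-{7-(TBSO)-2,2-dimethyl-6-(3-methylbut-2-en-1-yl)chroman-5-yl}ethenyl]-3,5-bis(TBSO)-6-[(2R)-3-methylbut-3-en-2-yl]phenol | C=C(C)[C@@H](C)c1c(O)c(/C=C/c2c(CC=C(C)C)c(O[Si](C)(C)C(C)(C)C)cc3OC(C)(C)CCc23)c(O[Si](C)(C)C(C)(C)C)cc1O[Si](C)(C)C(C)(C)C | intermediate (not isolated)
13 | 4,6-bis(TBSO)-2-[7-(TBSO)-2,2-dimethyl-6-(3-methylbut-2-en-1-yl)chroman-5-yl]-7-[(2R)-3-methylbut-3-en-2-yl]-1-benzofuran | C=C(C)[C@@H](C)c1c(O[Si](C)(C)C(C)(C)C)cc(O[Si](C)(C)C(C)(C)C)c2cc(-c3c(CC=C(C)C)c(O[Si](C)(C)C(C)(C)C)cc4OC(C)(C)CCc34)oc12 | intermediate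
14 | 2-[7-hydroxy-2,2-dimethyl-6-(3-methylbut-2-en-1-yl)-3,4-dihydro-2H-chromen-5-yl]-7-[(2R)-3-methylbut-3-en-2-yl]-1-benzofuran-4,6-diol | C=C(C)[C@@H](C)c1c(O)cc(O)c2cc(-c3c(CC=C(C)C)c(O)cc4c3CCC(C)(C)O4)oc12 | target

## Step count and risks

Total steps: 10. Longest linear sequence: 6 steps (1, 2, 3, 4, 9, 10; the bromochroman branch 5, 6, 7, 8, 9, 10 is equally long).

Three steps most likely to fail:

**Step 3 (enantioselective aromatic Claisen).** The Lewis acid may ionise the electron-rich tiglyl ether, giving racemic or linear C-alkylated material. The enantiomeric excess may be low, or the product salicylaldehyde may sequester the copper. Fallback, setting out from 3 and coming back at 4: 3 is heated without catalyst in N,N-diethylaniline at 160 °C (plain thermal aromatic Claisen rearrangement) to give racemic 2-hydroxy-3-(3-methylbut-3-en-2-yl)-4,6-bis(TBSO)benzaldehyde F1. F1 is resolved by preparative chromatography on a chiral stationary phase (SFC); the R enantiomer is 4, the S enantiomer is set aside, and the route continues unchanged.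

**Step 6 (double Claisen regiochemistry).** Part of the material may migrate to the carbon between the two oxygens, giving 2,4-diprenyl isomers that are hard to separate. Fallback, setting out from 6 and coming back at 9:
- 6 is bis-silylated (TBSCl, imidazole, DMF) to 1-bromo-3,5-bis(TBSO)benzene F2.
- F2 is iodinated twice, para to each silyloxy group and ortho to bromine (NIS, cat. TFA, MeCN), to 2-bromo-1,3-diiodo-4,6-bis(TBSO)benzene F3.
- F3 is coupled at both C–I bonds with Me2C=CHCH2ZnBr (Pd(OAc)2/CPhos, THF; Negishi coupling, C–I before C–Br, linear-selective) to 2-bromo-1,3-bis(3-methylbut-2-en-1-yl)-4,6-bis(TBSO)benzene F4.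
- F4 is desilylated (TBAF, THF) to 9.

**Step 9 (one-flask Heck union and oxidative furan closure).** The doubly ortho-substituted partners may couple slowly, and the electron-rich vinylphenol 5 can dimerise on warming. Residual palladium, phosphine and amine may consume or misdirect the oxidant. The phenol being oxidised also sits next to the isopropenyl group and a benzylic C–H, so quinone methide formation could erode the stereocentre. Fallback, setting out from 11 (with 4, bypassing 5) and coming back at 13:
- Bromine–lithium exchange on 11 (t-BuLi, THF, −78 °C) and quenching with DMF give 7-(TBSO)-2,2-dimethyl-6-(3-methylbut-2-en-1-yl)chromane-5-carbaldehyde F5.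
- Cross-McMurry coupling of F5 with salicylaldehyde 4 (TiCl4, Zn, pyridine, THF, reflux; low-valent titanium, the free ortho-hydroxyl biasing cross- over homo-coupling) gives hydroxystilbene 12, this time isolated and purified.
- Pure 12 is closed with PhI(OAc)2 in MeCN at 0 °C to 13, free of palladium, phosphine and amine.

## Further compounds

F1 | step 3 | racemic 2-hydroxy-3-(3-methylbut-3-en-2-yl)-4,6-bis(TBSO)benzaldehyde | C=C(C)C(C)c1c(O)c(C=O)c(O[Si](C)(C)C(C)(C)C)cc1O[Si](C)(C)C(C)(C)C
F2 | step 6 | 1-bromo-3,5-bis(TBSO)benzene | Brc1cc(O[Si](C)(C)C(C)(C)C)cc(O[Si](C)(C)C(C)(C)C)c1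
F3 | step 6 | 2-bromo-1,3-diiodo-4,6-bis(TBSO)benzene | Brc1c(I)c(O[Si](C)(C)C(C)(C)C)cc(O[Si](C)(C)C(C)(C)C)c1I
F4 | step 6 | 2-bromo-1,3-bis(3-methylbut-2-en-1-yl)-4,6-bis(TBSO)benzene | CC(C)=CCc1c(O[Si](C)(C)C(C)(C)C)cc(O[Si](C)(C)C(C)(C)C)c(CC=C(C)C)c1Br
F5 | step 9 | 7-(TBSO)-2,2-dimethyl-6-(3-methylbut-2-en-1-yl)chromane-5-carbaldehyde | CC(C)=CCc1c(O[Si](C)(C)C(C)(C)C)cc2OC(C)(C)CCc2c1C=O
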